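**Strategy.** Everything rests on opening the butenolide ring (O1, C2, C3, C4, C5) at the C2–C3 bond. C2 is carbon monoxide, C3 and its methyl group are the central and terminal carbons of an allene, and O1–C5 is a secondary allenyl carbinol. Ruthenium-catalysed cyclocarbonylation of this 2,3-allenol closes the ring and writes the C3 methyl group and the C3=C4 alkene in one operation; the precursor is an acyclic β-hydroxy sulfone. The sulfone on C6, left from joining the four-carbon head to the chain, then departs by E1cB across the acidic C5–H, so all C5/C6 diastereomers converge on the (Z)-C5=C6 ylidene. The chain derives from farnesyl chloride; hydrogenation sets C7.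

Key step: step 8

Remark on numbering: butenolide atoms are O1, C2 (C=O), C3 (C–CH3), C4 (=CH) and C5; the exocyclic alkene carbon is C6 and the methyl-bearing stereocentre, (S) in the target, is C7.
Assumption: the facial sense of the Ru–BINAP hydrogenation in step 3 is assigned by analogy with geraniol and 2-methylalk-2-enoic acids; should it prove opposite, the (R)-ligand would be used with no other change.
Assumption: 3-(chloromethyl)furan, (2E,6E)-farnesyl chloride and 3-(trimethylsilyl)prop-2-ynal are taken as purchased.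

**Step 1**
Reactants: 1 3-(chloromethyl)furan; 2 (2E,6E)-farnesyl chloride
Product: 4 3-[(3E,7E)-4,8,12-trimethyltrideca-3,7,11-trien-1-yl]furan, via furan-3-ylmethylmagnesium chloride 3 (not isolated)
Conditions: Mg, THF, rt; then 2, Li2CuCl4 (3 mol%), THF, 0 °C
Reagents that add atoms: none
Why: Copper-catalysed Grignard cross-coupling with a primary allylic chloride should proceed at the α-carbon (SN2 sense), so the 2E,6E geometry of the farnesyl unit is carried into the C20 chain without allylic transposition.

**Step 2**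
Reactants: 4 3-[(3E,7E)-4,8,12-trimethyltrideca-3,7,11-trien-1-yl]furan
Product: 5 (2E,6E,10E)-13-(furan-3-yl)-2,6,10-trimethyltrideca-2,6,10-trien-1-ol
Conditions: SeO2 (0.3 equiv), t-BuOOH (2 equiv), salicylic acid (0.1 equiv), CH2Cl2, 0 °C to rt, stopped at partial conversion
Reagents that add atoms: selenium dioxide, O=[Se]=O (catalytic oxygen carrier); tert-butyl hydroperoxide, CC(C)(C)OO (terminal oxygen source)
Why: Riley allylic oxidation (ene reaction, then [2,3]-sigmatropic shift) should select the E-methyl group of the terminal isopropylidene unit, the least hindered trisubstituted alkene, and give the (E)-allylic alcohol.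

**Step 3**
Reactants: 5 (2E,6E,10E)-13-(furan-3-yl)-2,6,10-trimethyltrideca-2,6,10-trien-1-ol
Product: 6 (2S,6E,10E)-13-(furan-3-yl)-2,6,10-trimethyltrideca-6,10-dien-1-ol
Conditions: Ru(OAc)2[(S)-BINAP] (1 mol%), H2 (100 atm), MeOH, 20 °C
Reagents that add atoms: none
Why: In this Noyori asymmetric hydrogenation the hydroxyl group binds ruthenium, so only the allylic C=C should be reduced (remote alkenes and furan untouched), and the (S)-ligand is expected to deliver hydrogen to the face that gives the (S)-configured C7 methyl centre.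

**Step 4**
Reactants: 6 (2S,6E,10E)-13-(furan-3-yl)-2,6,10-trimethyltrideca-6,10-dien-1-ol
Product: 7 (2S,6E,10E)-13-(furan-3-yl)-2,6,10-trimethyltrideca-6,10-dien-1-yl 4-methylbenzenesulfonate
Conditions: TsCl, Et3N, DMAP (cat.), CH2Cl2, 0 °C to rt
Reagents that add atoms: 4-methylbenzenesulfonyl chloride, Cc1ccc(cc1)S(Cl)(=O)=O
Why: O-Sulfonylation of the primary alcohol activates C6 for substitution without touching the adjacent stereocentre.

**Step 5**
Reactants: 7 (2S,6E,10E)-13-(furan-3-yl)-2,6,10-trimethyltrideca-6,10-dien-1-yl 4-methylbenzenesulfonate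
Product: 8 3-[(3E,7E,12S)-4,8,12-trimethyl-13-(phenylsulfonyl)trideca-3,7-dien-1-yl]furan
Conditions: PhSO2Na, n-Bu4NI (cat.), DMF, 70 °C
Reagents that add atoms: sodium benzenesulfinate, [Na+].[O-]S(=O)c1ccccc1
Why: SN2 displacement of the primary tosylate by the sulfur atom of the sulfinate (S-alkylation) installs the group that later acidifies C6 and serves as its leaving group.

**Step 6**
Reactants: 8 3-[(3E,7E,12S)-4,8,12-trimethyl-13-(phenylsulfonyl)trideca-3,7-dien-1-yl]furan; 9 3-(trimethylsilyl)prop-2-ynal
Product: 11 (5S,9E,13E)-16-(furan-3-yl)-5,9,13-trimethyl-4-(phenylsulfonyl)hexadeca-9,13-dien-1-yn-3-ol (diastereomer mixture at C3/C4), via silylalkyne adduct 10 (not isolated)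
Conditions: LDA, THF, −78 °C; 9, −78 °C; AcOH; then K2CO3, MeOH, 0 °C
Reagents that add atoms: none
Why: 1,2-Addition of the α-sulfonyl carbanion to the ynal (the addition half of a Julia olefination) and methanolysis of the C–Si bond should give the terminal alkyne; the two new centres are left uncontrolled because step 8 erases both, and the C7 centre is β to the carbanion and cannot epimerise.

**Step 7**
Reactants: 11 (5S,9E,13E)-16-(furan-3-yl)-5,9,13-trimethyl-4-(phenylsulfonyl)hexadeca-9,13-dien-1-yn-3-ol
Product: 12 (6S,10E,14E)-17-(furan-3-yl)-6,10,14-trimethyl-5-(phenylsulfonyl)heptadeca-1,2,10,14-tetraen-4-ol (diastereomer mixture at C4/C5)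
Conditions: CuI (0.5 equiv), Cy2NH (1.8 equiv), (CH2O)n (2.5 equiv), 1,4-dioxane, reflux
Reagents that add atoms: paraformaldehyde (as formaldehyde), C=O
Why: Crabbé homologation (Mannich reaction of the copper acetylide, then copper-mediated 1,5-hydride transfer with loss of imine) should turn the terminal alkyne into the terminal allene, a transformation established for free secondary propargylic alcohols.

**Step 8**
Reactants: 12 (6S,10E,14E)-17-(furan-3-yl)-6,10,14-trimethyl-5-(phenylsulfonyl)heptadeca-1,2,10,14-tetraen-4-ol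
Product: 14 (5Z)-5-[(2S,6E,10E)-13-(furan-3-yl)-2,6,10-trimethyltrideca-6,10-dien-1-ylidene]-3-methylfuran-2(5H)-one, via sulfonyl butenolide 13 (not isolated)
Conditions: Ru3(CO)12 (2 mol%), CO (10 atm), Et3N, 1,4-dioxane, 100 °C; then vent, DBU, 0 °C to rt
Reagents that add atoms: carbon monoxide, [C-]#[O+]
Why: Oxidative addition of the O–H bond to a zerovalent ruthenium carbonyl and CO insertion into the Ru–O bond give an alkoxycarbonyl ruthenium hydride, whose carbonyl carbon then migrates onto the central allene carbon, closing the ring through the new C2–C3 bond and leaving a π-allyl ruthenium hydride that reductively eliminates C–H at the CH2 terminus to write the C3 methyl group and the C3=C4 alkene. The closest known reaction type is the Ru3(CO)12/Et3N cyclic carbonylation of 2,3-allenols to 3-methylfuran-2(5H)-ones. The single ring closes by a five-membered migratory insertion that is exo to the terminal allene π-bond (5-exo), enforced by the two-atom O1–C2 tether. No new stereocentre has to be controlled: DBU removes the acidic C5–H of 13 and benzenesulfinate leaves from C6 (E1cB), which erases the C5 and C6 centres of all four diastereomers, and the ylidene is expected in the more stable Z geometry (chain beside O1, away from C4–H) because the elimination passes through the planar furanolate and sulfinate loss is reversible. The step needs carbonyl delivery to the central allene carbon with hydrogen to the terminus, secured by the tether and by the conjugation gained, and chemoselectivity over the furan and the two trisubstituted alkenes, which should not insert under these conditions. The C7 centre is not acidic in 12 or 13, and base contact after elimination is kept short and cold.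

**Compound list**
1 | 3-(chloromethyl)furan | ClCc1ccoc1 | starting material
2 | (2E,6E)-farnesyl chloride, (2E,6E)-1-chloro-3,7,11-trimethyldodeca-2,6,10-triene | CC(C)=CCC/C(C)=C/CC/C(C)=C/CCl | starting material
3 | furan-3-ylmethylmagnesium chloride | Cl[Mg]Cc1ccoc1 | intermediate
4 | 3-[(3E,7E)-4,8,12-trimethyltrideca-3,7,11-trien-1-yl]furan | CC(C)=CCC/C(C)=C/CC/C(C)=C/CCc1ccoc1 | intermediate
5 | (2E,6E,10E)-13-(furan-3-yl)-2,6,10-trimethyltrideca-2,6,10-trien-1-ol | OC/C(C)=C/CC/C(C)=C/CC/C(C)=C/CCc1ccoc1 | intermediate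
6 | (2S,6E,10E)-13-(furan-3-yl)-2,6,10-trimethyltrideca-6,10-dien-1-ol | OC[C@@H](C)CCC/C(C)=C/CC/C(C)=C/CCc1ccoc1 | intermediate
7 | (2S,6E,10E)-13-(furan-3-yl)-2,6,10-trimethyltrideca-6,10-dien-1-yl 4-methylbenzenesulfonate | Cc1ccc(cc1)S(=O)(=O)OC[C@@H](C)CCC/C(C)=C/CC/C(C)=C/CCc1ccoc1 | intermediate
8 | 3-[(3E,7E,12S)-4,8,12-trimethyl-13-(phenylsulfonyl)trideca-3,7-dien-1-yl]furan | O=S(=O)(C[C@@H](C)CCC/C(C)=C/CC/C(C)=C/CCc1ccoc1)c1ccccc1 | intermediate
9 | 3-(trimethylsilyl)prop-2-ynal | C[Si](C)(C)C#CC=O | starting material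
10 | (5S,9E,13E)-16-(furan-3-yl)-5,9,13-trimethyl-4-(phenylsulfonyl)-1-(trimethylsilyl)hexadeca-9,13-dien-1-yn-3-ol, diastereomer mixture at C3/C4 | C[Si](C)(C)C#CC(O)C(S(=O)(=O)c1ccccc1)[C@@H](C)CCC/C(C)=C/CC/C(C)=C/CCc1ccoc1 | intermediate
11 | (5S,9E,13E)-16-(furan-3-yl)-5,9,13-trimethyl-4-(phenylsulfonyl)hexadeca-9,13-dien-1-yn-3-ol, diastereomer mixture at C3/C4 | C#CC(O)C(S(=O)(=O)c1ccccc1)[C@@H](C)CCC/C(C)=C/CC/C(C)=C/CCc1ccoc1 | intermediate
12 | (6S,10E,14E)-17-(furan-3-yl)-6,10,14-trimethyl-5-(phenylsulfonyl)heptadeca-1,2,10,14-tetraen-4-ol, diastereomer mixture at C4/C5 | C=C=CC(O)C(S(=O)(=O)c1ccccc1)[C@@H](C)CCC/C(C)=C/CC/C(C)=C/CCc1ccoc1 | intermediate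
13 | 5-[(2S,6E,10E)-13-(furan-3-yl)-2,6,10-trimethyl-1-(phenylsulfonyl)trideca-6,10-dien-1-yl]-3-methylfuran-2(5H)-one, diastereomer mixture at ring C5 and the sulfonyl carbon | CC1=CC(OC1=O)C(S(=O)(=O)c1ccccc1)[C@@H](C)CCC/C(C)=C/CC/C(C)=C/CCc1ccoc1 | intermediate
14 | (5Z)-5-[(2S,6E,10E)-13-(furan-3-yl)-2,6,10-trimethyltrideca-6,10-dien-1-ylidene]-3-methylfuran-2(5H)-one | CC1=C/C(=C/[C@@H](C)CCC/C(C)=C/CC/C(C)=C/CCc2ccoc2)OC1=O | target

**Step count.** Total: 8 steps. Longest linear sequence: 8 steps (from 1 or 2 to 14).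

**Steps most likely to fail**

Step 8. The β-hydroxy sulfone may fragment by base-induced retro-addition at 100 °C. Sulfinate released by premature elimination may bind and deactivate the ruthenium carbonyl. Prolonged DBU contact may erode C7. The fallback avoids the allene and the heating: it sets out from sulfone 8 and comes back at 13. Deprotonation of 8 (LDA, THF, −78 °C) and addition to but-2-ynal should give (6S,10E,14E)-17-(furan-3-yl)-6,10,14-trimethyl-5-(phenylsulfonyl)heptadeca-10,14-dien-2-yn-4-ol F1. Hydroxyl-directed trans-hydroalumination with NaAlH2(OCH2CH2OCH3)2 (THF, 0 °C) and iodination (I2, −78 °C) should give (2Z,6S,10E,14E)-17-(furan-3-yl)-2-iodo-6,10,14-trimethyl-5-(phenylsulfonyl)heptadeca-2,10,14-trien-4-ol F2. Carbonylative lactonisation of this (Z)-γ-iodoallylic alcohol with Pd(PPh3)4, CO (1 atm) and K2CO3 in THF at rt should deliver the sulfonyl butenolide 13, which is treated with DBU as in step 8 to give 14.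

Step 3. Enantioface discrimination may be insufficient for a 2-methyl-substituted allylic alcohol, and ruthenium hydride may isomerise the allylic alcohol to the saturated aldehyde. The fallback changes the directing group to a carboxylate, a substrate class with firm precedent; it sets out from 5 and comes back at 6. Oxidation with MnO2 (CH2Cl2) should give (2E,6E,10E)-13-(furan-3-yl)-2,6,10-trimethyltrideca-2,6,10-trienal F3. Pinnick oxidation (NaClO2, NaH2PO4, 2-methylbut-2-ene, t-BuOH/H2O) should give (2E,6E,10E)-13-(furan-3-yl)-2,6,10-trimethyltrideca-2,6,10-trienoic acid F4. Hydrogenation with Ru(OAc)2[(S)-H8-BINAP] (H2, MeOH) should give (2S,6E,10E)-13-(furan-3-yl)-2,6,10-trimethyltrideca-6,10-dienoic acid F5. Reduction with LiAlH4 (Et2O, 0 °C) returns alcohol 6.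

Step 2. Site selectivity among three trisubstituted alkenes may be poor, and the peroxide may degrade the furan ring. The fallback oxidises before the furan is introduced; it sets out from 2 and Grignard reagent 3 and comes back at 5. Treatment of 2 with KOAc in DMF gives (2E,6E)-farnesyl acetate F6 (also purchasable). Catalytic SeO2/t-BuOOH oxidation should give (2E,6E,10E)-12-hydroxy-3,7,11-trimethyldodeca-2,6,10-trien-1-yl acetate F7. Copper-catalysed coupling of F7 with an excess of 3 (Li2CuCl4, THF, −20 °C; the first equivalent is consumed by the hydroxyl group) should give 5.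

**Further compounds**
F1 | step 8 | (6S,10E,14E)-17-(furan-3-yl)-6,10,14-trimethyl-5-(phenylsulfonyl)heptadeca-10,14-dien-2-yn-4-ol | CC#CC(O)C(S(=O)(=O)c1ccccc1)[C@@H](C)CCC/C(C)=C/CC/C(C)=C/CCc1ccoc1
F2 | step 8 | (2Z,6S,10E,14E)-17-(furan-3-yl)-2-iodo-6,10,14-trimethyl-5-(phenylsulfonyl)heptadeca-2,10,14-trien-4-ol | I/C(C)=C\C(O)C(S(=O)(=O)c1ccccc1)[C@@H](C)CCC/C(C)=C/CC/C(C)=C/CCc1ccoc1
F3 | step 3 | (2E,6E,10E)-13-(furan-3-yl)-2,6,10-trimethyltrideca-2,6,10-trienal | O=C/C(C)=C/CC/C(C)=C/CC/C(C)=C/CCc1ccoc1
F4 | step 3 | (2E,6E,10E)-13-(furan-3-yl)-2,6,10-trimethyltrideca-2,6,10-trienoic acid | OC(=O)/C(C)=C/CC/C(C)=C/CC/C(C)=C/CCc1ccoc1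
F5 | step 3 | (2S,6E,10E)-13-(furan-3-yl)-2,6,10-trimethyltrideca-6,10-dienoic acid | OC(=O)[C@@H](C)CCC/C(C)=C/CC/C(C)=C/CCc1ccoc1
F6 | step 2 | (2E,6E)-farnesyl acetate | CC(C)=CCC/C(C)=C/CC/C(C)=C/COC(C)=O
F7 | step 2 | (2E,6E,10E)-12-hydroxy-3,7,11-trimethyldodeca-2,6,10-trien-1-yl acetate | OC/C(C)=C/CC/C(C)=C/CC/C(C)=C/COC(C)=O
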